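## Analysis of the target

Target 26 is a single oxane ring. In the numbering O1, C2, C3, C4, C5, C6 it carries a 4-hydroxyphenyl group on C2, an (E)-3-(4-hydroxyphenyl)prop-2-enyl chain on C3 and a hydroxy(4-hydroxyphenyl)methyl arm on C5; C4 and C6 are CH2 groups. There are four stereocentres: C2 (R), C3 (S) and C5 (R), whose three substituents all lie on one face of the ring, and the exocyclic carbinol carbon (R). No chair places all three ring substituents equatorial, so the all-cis pattern cannot be left to equilibration, least of all at C5 while the arm is at the ketone level. The carbinol centre lies outside the ring next to C5, whose ring neighbours C4 and C6 differ little in size, so it needs reagent control. The sensitive groups are three free phenols, two benzylic C–O bonds para to an oxygen donor (C2–O1 and the carbinol C–OH, both prone to ionise towards quinone-methide-type cations), and the E-styrene. The difficulty is therefore to place three nearly identical electron-rich aryl groups on a kinetically defined all-cis oxane without strong acid late in the route. The strategy rests on one feature: the CH= carbon of the C3 chain and the carbinol carbon on C5 sit on the same face, 1,3 across C4. A bond between them closes a cyclohexene (C3, CH2, CH=, C(aryl), C5, C4) and makes the oxane one ring of a 3-oxabicyclo[3.3.1]non-6-ene, in which C3 and C5 must be cis.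

## Retrosynthetic reasoning

26 from 25. The three phenols are unmasked last, because free phenols and para-hydroxybenzylic C–O bonds would not survive the Lewis-acid, oxidative and organometallic steps.

25 from 23 and 24; 23 from 22. The styrene C=C is cut by a cross-metathesis transform, since that bond forms under neutral conditions with thermodynamic E control and brings in the third aryl group as the simple styrene 24. The carbinol C–H bond of 23 is traced to ketone 22, so that this centre is set by a reagent-controlled hydride reduction. The reduction comes before the metathesis so that the epimerisable ketone is carried through as few steps as possible.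

22 from 21; 21 from 19. The terminal alkene carbon of 22 is removed to give aldehyde 21. The ketone carbon on C5 and the aldehyde carbon of the C3 arm in 21 are then recognised as the two ends of one cleaved C=C bond, and reconnecting them gives bicycle 19 (through diol 20 in the forward sense). This turns the cis C3/C5 relationship into a consequence of ring topology. The forward cleavage also releases the two arms already differentiated: an aryl ketone on C5 and a two-carbon aldehyde on C3.

19 from 16. The C5–C6 bond is cut. In the forward direction the O–CH2 carbon of the methoxymethyl ether of 16 is ionised to oxocarbenium ion 17 and adds to the ring alkene. It adds at the unsubstituted carbon, because that gives a six-membered ring and the benzylic cation 18, which can lose a proton only away from the bridgehead. No other bond of the oxane can be formed with the C5 configuration fixed by a bridge.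

16 from 14 and 15; 14 from 13. The acetal carbon comes from 15 by O-alkylation. The carbinol C–H bond of 14 goes back to ketone 13, because the ring carbon next to it carries two almost equivalent CH2 groups and offers no substrate bias. The C2 configuration must therefore come from the reagent.

13 from 10 and 11 (through 12); 10 from 9. The acyl–aryl bond is cut to Weinreb amide 10 and the aryl Grignard reagent 12 made from bromide 11. This gives the ketone without over-addition and without exposing the α-stereocentre to base. Amide 10 comes from imide 9 by exchange of the auxiliary.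

9 from 5 and 8. Two ring bonds of the cyclohexene are cut in a Diels–Alder transform. The forward reaction must give the 1,4 ("para") regiochemistry and the (S) ring centre, which becomes C3 of 26. Both follow from the polarised 2-aryl diene 5 and the chelated acrylimide 8 of a benzyl-substituted oxazolidinone, whose facial bias is dependable.

8 from 6 and 7; 5 from 4; 4 from 2 and 3; 2 from 1. The dienophile is an N-acylation. The diene comes from dehydration of the tertiary allylic alcohol 4, made by vinyl addition of 3 to the silylated ketone 2, which is 1 with its phenol protected.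

## Alternatives that were turned down

Alternative 1: Two-directional anti-aldol on a glutarate.
- Disconnection: the C2–C3 bond and the bond from C5 to the carbinol carbon, both as aldol bonds. The carbons that become the C3-arm CH2, C3, C4, C5 and C6 are a glutaric acid unit, carried as bis-imide A1, and both aryl carbinols come from aldehyde A2.
- Forward key step: soft enolisation of both ends of A1 (MgCl2, Et3N, Me3SiCl) and two anti-selective additions to A2 give the twofold-symmetric adduct A3.
- For: A3 holds all four stereocentres of 26 in the correct relative and absolute sense, from cheap achiral carbons and a catalytic magnesium salt. On stereocentres made per step, and probably on step count, it is stronger than the chosen route.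
- Against: no ring is closed, and the two equivalent ends must then take different roles. One imide carbonyl has to become C6 and be joined to the distal benzylic oxygen as an ether. The other has to be reduced fully and bonded to an sp2 carbon. These operations run beside two 4-silyloxybenzylic carbinols that are β to carbonyl groups, so retro-aldol, elimination and ionisation all threaten. The aldol is run twice on one molecule with a deactivated, electron-rich aldehyde, so selectivity errors multiply.
- Comparison: the chosen strategy is longer. In return it obtains the ring and the C3/C5 relationship from topology rather than from two acyclic inductions and a selective etherification, and the unzipping delivers the two arms already differentiated with their aryl groups in place.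

Alternative 2: Endo oxa-Diels–Alder.
- Disconnection: C2–C3 and O1–C6 across a dihydropyran. Aldehyde A2 is the heterodienophile, and the (1Z,3E)-1-methoxydiene A4 carries the C3 arm as a 2-(4-methoxybenzyloxy)ethyl group and the C5 arm as a silyloxymethyl group.
- Forward key step: cycloaddition under the CrCl complex (trivalent chromium) of the tridentate Schiff base from 3-(1-adamantyl)-5-methylsalicylaldehyde and cis-1-aminoindan-2-ol gives the all-cis acetal A5.
- For: the ring, O1 and the C2 and C3 centres arise in one catalytic enantioselective step. On that point it is stronger than the chosen route, which spends an auxiliary and a separate reduction on the same two centres.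
- Against: A2 is a poor heterodienophile because of its para oxygen donor, and A4 is a hindered diene of defined geometry that must itself be built. C5 is still sp2 in A5, so it must be set by hydrogenation beside a benzylic C–O bond and a benzyl-type ether. The C6 methoxy group must be removed by ionic reduction through an oxocarbenium ion on the oxygen that also holds the ionisable C2. Both arms arrive as protected primary alcohols and need deprotection, oxidation, aryl addition or olefination and, for the C5 arm, a further stereoselective reduction.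
- Comparison: the chosen strategy reaches the aryl ketone on C5 and the aldehyde on the C3 arm in one cleavage, and fixes C5 by a bridge rather than by a facial hydrogenation.

Alternative 3: Achmatowicz ring expansion.
- Disconnection: O1–C6, with C3 to C6 taken from the furan of carbinol A6.
- Forward key step: N-bromosuccinimide in aqueous THF oxidises the furan, and the carbinol oxygen closes on the freed aldehyde carbon to give pyranone A7.
- For: the oxygenated six-membered ring is reached very quickly, C2 can come from an asymmetric ketone reduction, and an ester already marks C5. It is stronger than the chosen route on early step count.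
- Against: A7 has one of the four stereocentres, and that one is benzylic, α-oxygenated and α to the C3 ketone, so it enolises easily. The C3 carbonyl must become a CH carrying a three-carbon chain, the C6 lactol must be reduced to CH2 through an oxocarbenium ion next to the ionisable C2, and the ester must become an aryl carbinol. C3 and C5 would have to be set on a flattened ring with no clear bias for the all-cis pattern. A6 is a doubly activated carbinol with an arene open to bromination, and its ester slows the furan oxidation.
- Comparison: in the chosen strategy the three ring centres are settled once the key step is over, whereas here most of the stereochemical work lies after it.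

Key step: step 10

## Route

Remark: compounds 3, 6, 7, 11, 15 and 24 are taken as purchased. TBS is tert-butyldimethylsilyl. The oxane numbering O1, C2 (aryl), C3, C4, C5, C6 is used for the monocyclic compounds and for the corresponding atoms of the bicycle.

Step 1
Reactants: 1 4'-hydroxyacetophenone
Product: 2 1-{4-[(tert-butyldimethylsilyl)oxy]phenyl}ethan-1-one
Conditions: TBSCl, imidazole, DMF, 20 °C
Reagents that add atoms: tert-butyldimethylsilyl chloride, CC(C)(C)[Si](C)(C)Cl
Why: Standard silylation of a phenol; the silyl ether removes the acidic OH for the organometallic and Lewis-acid steps and falls to fluoride at the end.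

Step 2
Reactants: 2 1-{4-[(tert-butyldimethylsilyl)oxy]phenyl}ethan-1-one; 3 vinylmagnesium bromide
Product: 4 2-{4-[(tert-butyldimethylsilyl)oxy]phenyl}but-3-en-2-ol (racemic)
Conditions: THF, −20 to 0 °C; aq. NH4Cl
Reagents that add atoms: none
Why: Grignard 1,2-addition to an aryl methyl ketone; the new stereocentre is irrelevant because step 3 removes it.

Step 3
Reactants: 4 2-{4-[(tert-butyldimethylsilyl)oxy]phenyl}but-3-en-2-ol
Product: 5 tert-butyl[4-(buta-1,3-dien-2-yl)phenoxy]dimethylsilane
Conditions: Burgess reagent (MeO2C–N(−)–SO2–N(+)Et3), THF, 50 °C, trace of BHT; used at once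
Reagents that add atoms: none
Why: Burgess dehydration of a tertiary alcohol by syn elimination of the sulfamate; only the methyl group offers a β-hydrogen leading to a stable alkene, so the 2-aryl-1,3-diene should be the only product, and the neutral conditions spare this acid-sensitive diene.

Step 4
Reactants: 6 (4R)-4-benzyl-1,3-oxazolidin-2-one; 7 acryloyl chloride
Product: 8 (4R)-4-benzyl-3-(prop-2-enoyl)-1,3-oxazolidin-2-one
Conditions: LiCl, Et3N, THF, −20 to 20 °C
Reagents that add atoms: none
Why: N-acylation of the oxazolidinone under lithium chloride and amine activation, which avoids the strongly basic lithium salt that polymerises acryloyl derivatives.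

Step 5
Reactants: 5 tert-butyl[4-(buta-1,3-dien-2-yl)phenoxy]dimethylsilane; 8 (4R)-4-benzyl-3-(prop-2-enoyl)-1,3-oxazolidin-2-one
Product: 9 (4R)-4-benzyl-3-[(1S)-4-{4-[(tert-butyldimethylsilyl)oxy]phenyl}cyclohex-3-ene-1-carbonyl]-1,3-oxazolidin-2-one
Conditions: Et2AlCl (1.4 equiv), 5 (2 equiv), CH2Cl2, −78 °C
Reagents that add atoms: none
Why: Auxiliary-controlled Diels–Alder reaction: excess Et2AlCl forms the cationic chelate of both imide carbonyls with the acryloyl unit s-cis, the benzyl group of the (R)-auxiliary covers the Si face of the α-carbon, and the diene adds to the Re face to give the (S) ring centre (later C3); the larger terminal coefficient of the 2-aryl diene meets the β-carbon, which gives the 1,4 regiochemistry.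

Step 6
Reactants: 9 (4R)-4-benzyl-3-[(1S)-4-{4-[(tert-butyldimethylsilyl)oxy]phenyl}cyclohex-3-ene-1-carbonyl]-1,3-oxazolidin-2-one
Product: 10 (1S)-4-{4-[(tert-butyldimethylsilyl)oxy]phenyl}-N-methoxy-N-methylcyclohex-3-ene-1-carboxamide
Conditions: MeNH(OMe)·HCl, AlMe3, CH2Cl2, −20 to 0 °C
Reagents that add atoms: N,O-dimethylhydroxylamine hydrochloride, CNOC.Cl
Why: Transamination of the imide with the aluminium amide made in the flask; the exocyclic carbonyl is the more electrophilic one, the conditions are not basic enough to touch the α-centre, and auxiliary 6 is released for recovery.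

Step 7
Reactants: 10 (1S)-4-{4-[(tert-butyldimethylsilyl)oxy]phenyl}-N-methoxy-N-methylcyclohex-3-ene-1-carboxamide; 11 (4-bromophenoxy)(tert-butyl)dimethylsilane
Product: 13 {4-[(tert-butyldimethylsilyl)oxy]phenyl}[(1S)-4-{4-[(tert-butyldimethylsilyl)oxy]phenyl}cyclohex-3-en-1-yl]methanone, via aryl Grignard reagent 12 (not isolated)
Conditions: 11, Mg, THF, 40 °C; then 10, 0 °C; aq. NH4Cl
Reagents that add atoms: none
Why: Weinreb ketone synthesis: the chelated tetrahedral adduct stops at single addition and releases the ketone only on quench, so neither over-addition nor epimerisation of the α-centre is expected.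

Step 8
Reactants: 13 {4-[(tert-butyldimethylsilyl)oxy]phenyl}[(1S)-4-{4-[(tert-butyldimethylsilyl)oxy]phenyl}cyclohex-3-en-1-yl]methanone
Product: 14 (R)-{4-[(tert-butyldimethylsilyl)oxy]phenyl}[(1S)-4-{4-[(tert-butyldimethylsilyl)oxy]phenyl}cyclohex-3-en-1-yl]methanol
Conditions: (S)-1-methyl-3,3-diphenyltetrahydro-1H,3H-pyrrolo[1,2-c][1,3,2]oxazaborole (0.2 equiv), catecholborane, toluene, −78 to −40 °C
Reagents that add atoms: none
Why: Corey–Bakshi–Shibata reduction with the aryl group as the large substituent, so the (S)-catalyst should give the (R)-carbinol (later C2) in the sense that turns acetophenone into (R)-1-phenylethanol; catecholborane does not hydroborate the ring alkene, the neutral medium leaves the α-centre intact, and the minor carbinol epimer should be removable by chromatography.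

Step 9
Reactants: 14 (R)-{4-[(tert-butyldimethylsilyl)oxy]phenyl}[(1S)-4-{4-[(tert-butyldimethylsilyl)oxy]phenyl}cyclohex-3-en-1-yl]methanol; 15 chloromethyl methyl ether
Product: 16 tert-butyl(4-{(R)-(methoxymethoxy)[(1S)-4-{4-[(tert-butyldimethylsilyl)oxy]phenyl}cyclohex-3-en-1-yl]methyl}phenoxy)dimethylsilane
Conditions: i-Pr2NEt, Bu4NI (cat.), CH2Cl2, 0 to 20 °C
Reagents that add atoms: none
Why: O-alkylation of a secondary alcohol with an α-chloro ether under amine base; the C–O bond of the stereocentre is not touched, and the acetal carbon introduced here becomes C6.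

Step 10
Reactants: 16 tert-butyl(4-{(R)-(methoxymethoxy)[(1S)-4-{4-[(tert-butyldimethylsilyl)oxy]phenyl}cyclohex-3-en-1-yl]methyl}phenoxy)dimethylsilane
Product: 19 (1S,2R,5S)-2,6-bis{4-[(tert-butyldimethylsilyl)oxy]phenyl}-3-oxabicyclo[3.3.1]non-6-ene, via oxocarbenium triflate 17 (not isolated), via benzylic cation triflate 18 (not isolated)
Conditions: Me3SiOTf (1.5 equiv), 2,6-di-tert-butyl-4-methylpyridine (2 equiv), CH2Cl2 (0.02 M), −78 to −40 °C
Reagents that add atoms: none
Why: Me3SiOTf silylates the less hindered methoxy oxygen of the acetal and MeOSiMe3 leaves, so 16 becomes the O-alkylated CH2=O+ ion 17, the ionisation that underlies Prins cyclisations of methoxymethyl ethers. With the side chain axial on the cyclohexene half-chair the CH2=O+ carbon lies over the ring alkene and bonds to its unsubstituted carbon, because only this regiochemistry gives a six-membered ring and the tertiary benzylic cation 18, which the 4-silyloxyphenyl group stabilises. The oxane closes through a chair-like arrangement that is exo with respect to the alkene (only the attacked carbon enters the new ring) and endo with respect to C=O+; attack at the aryl-bearing carbon would need a seven-membered ring and a secondary cation. Cation 18 loses a proton from the adjacent ring CH2; loss towards the bridgehead would give an anti-Bredt alkene, so the C6=C7 styrene of 19 is the only alkene available. The closest known reaction type is the Prins cyclisation of cyclohex-3-enyl carbinols with aldehydes or their acetals to 3-oxabicyclo[3.3.1]nonenes. The new stereocentre (C5 of the oxane, C5 of the bicycle) is fixed by topology, since the O–CH2 tether reaches the alkene only on the ring face that carries the side chain, so C5 forms cis to C3. The (R)-carbinol and (S)-ring relationship of 16 places the C2 aryl group equatorial on the forming oxane chair, which is the lower-energy transition state and maps onto the all-cis pattern of 26. The step also needs acetal ionisation to win over heterolysis of the electron-rich benzylic C2–O bond, which low temperature, the hindered base and fast intramolecular capture by the nucleophilic styrene should secure.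

Step 11
Reactants: 19 (1S,2R,5S)-2,6-bis{4-[(tert-butyldimethylsilyl)oxy]phenyl}-3-oxabicyclo[3.3.1]non-6-ene
Product: 21 2-[(2R,3R,5R)-5-{4-[(tert-butyldimethylsilyl)oxy]benzoyl}-2-{4-[(tert-butyldimethylsilyl)oxy]phenyl}oxan-3-yl]acetaldehyde, via cis-diol 20 (not isolated)
Conditions: OsO4 (2 mol%), NaIO4 (4 equiv), 2,6-lutidine, dioxane–H2O (3:1), 20 °C
Reagents that add atoms: osmium tetroxide, O=[Os](=O)(=O)=O; sodium periodate, [Na+].[O-]I(=O)(=O)=O
Why: Lemieux–Johnson oxidation: OsO4 should dihydroxylate the only alkene from the face remote from the oxygen bridge (either face would serve) and NaIO4 cleaves the glycol, so the aryl-bearing carbon becomes the ketone on C5 and the CH carbon the aldehyde of the C3 arm; 2,6-lutidine keeps the medium near neutral so that C5, now α to a ketone, is not epimerised.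

Step 12
Reactants: 21 2-[(2R,3R,5R)-5-{4-[(tert-butyldimethylsilyl)oxy]benzoyl}-2-{4-[(tert-butyldimethylsilyl)oxy]phenyl}oxan-3-yl]acetaldehyde
Product: 22 {4-[(tert-butyldimethylsilyl)oxy]phenyl}[(3R,5S,6R)-6-{4-[(tert-butyldimethylsilyl)oxy]phenyl}-5-(prop-2-en-1-yl)oxan-3-yl]methanone
Conditions: Ph3PCH3Br (1.3 equiv), KN(SiMe3)2 (1.2 equiv), THF, 0 °C; then 21, −78 to −20 °C
Reagents that add atoms: methyltriphenylphosphonium bromide, C[P+](c1ccccc1)(c1ccccc1)c1ccccc1.[Br-]
Why: Wittig methylenation: the non-stabilised ylide adds to the aldehyde far faster than to the hindered, electron-rich aryl ketone at low temperature, and using less base than phosphonium salt leaves no free amide to enolise C5 or open the β-alkoxy ketone.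

Step 13
Reactants: 22 {4-[(tert-butyldimethylsilyl)oxy]phenyl}[(3R,5S,6R)-6-{4-[(tert-butyldimethylsilyl)oxy]phenyl}-5-(prop-2-en-1-yl)oxan-3-yl]methanone
Product: 23 (R)-{4-[(tert-butyldimethylsilyl)oxy]phenyl}[(3R,5S,6R)-6-{4-[(tert-butyldimethylsilyl)oxy]phenyl}-5-(prop-2-en-1-yl)oxan-3-yl]methanol
Conditions: 1-methyl-3,3-diphenyltetrahydro-1H,3H-pyrrolo[1,2-c][1,3,2]oxazaborole (0.3 equiv, enantiomer giving the (R)-carbinol), catecholborane, toluene, −78 to −40 °C
Reagents that add atoms: none
Why: Second Corey–Bakshi–Shibata reduction, in which the appropriate catalyst enantiomer should set the exocyclic (R)-carbinol by reagent control; the non-basic conditions leave C5 untouched and catecholborane does not hydroborate the terminal alkene without a metal catalyst.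

Step 14
Reactants: 23 (R)-{4-[(tert-butyldimethylsilyl)oxy]phenyl}[(3R,5S,6R)-6-{4-[(tert-butyldimethylsilyl)oxy]phenyl}-5-(prop-2-en-1-yl)oxan-3-yl]methanol; 24 tert-butyl(4-ethenylphenoxy)dimethylsilane
Product: 25 (R)-{4-[(tert-butyldimethylsilyl)oxy]phenyl}{(3R,5S,6R)-6-{4-[(tert-butyldimethylsilyl)oxy]phenyl}-5-[(2E)-3-{4-[(tert-butyldimethylsilyl)oxy]phenyl}prop-2-en-1-yl]oxan-3-yl}methanol
Conditions: second-generation Hoveyda–Grubbs catalyst RuCl2(H2IMes)(=CH-C6H4-2-O-i-Pr) (5 mol%), 24 (4 equiv), CH2Cl2, 40 °C
Reagents that add atoms: none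
Why: Olefin cross-metathesis of an unhindered terminal alkene with a styrene, driven by loss of ethene; secondary metathesis equilibrates the β-alkylstyrene towards the E isomer, and the neutral conditions tolerate the free benzylic alcohol and the silyl ethers.

Step 15
Reactants: 25 (R)-{4-[(tert-butyldimethylsilyl)oxy]phenyl}{(3R,5S,6R)-6-{4-[(tert-butyldimethylsilyl)oxy]phenyl}-5-[(2E)-3-{4-[(tert-butyldimethylsilyl)oxy]phenyl}prop-2-en-1-yl]oxan-3-yl}methanol
Product: 26 4-[(1E)-3-{(2R,3S,5R)-5-[(R)-hydroxy(4-hydroxyphenyl)methyl]-2-(4-hydroxyphenyl)oxan-3-yl}prop-1-en-1-yl]phenol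
Conditions: Bu4NF (3.5 equiv), AcOH (3.5 equiv), THF, 0 °C
Reagents that add atoms: none
Why: Fluoride cleavage of the three aryl silyl ethers; the acetic acid buffer avoids both the strong acid that would ionise the para-hydroxybenzylic C–O bonds and a strongly basic phenoxide medium, and no stereocentre is involved.

## Compound list

1 | 4'-hydroxyacetophenone | CC(=O)c1ccc(O)cc1 | starting material
2 | 1-{4-[(tert-butyldimethylsilyl)oxy]phenyl}ethan-1-one | CC(=O)c1ccc(O[Si](C)(C)C(C)(C)C)cc1 | intermediate
3 | vinylmagnesium bromide | C=C[Mg]Br | starting material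
4 | 2-{4-[(tert-butyldimethylsilyl)oxy]phenyl}but-3-en-2-ol (racemic) | CC(O)(C=C)c1ccc(O[Si](C)(C)C(C)(C)C)cc1 | intermediate
5 | tert-butyl[4-(buta-1,3-dien-2-yl)phenoxy]dimethylsilane | C=CC(=C)c1ccc(O[Si](C)(C)C(C)(C)C)cc1 | intermediate
6 | (4R)-4-benzyl-1,3-oxazolidin-2-one | O=C1N[C@H](Cc2ccccc2)CO1 | starting material
7 | acryloyl chloride | C=CC(=O)Cl | starting material
8 | (4R)-4-benzyl-3-(prop-2-enoyl)-1,3-oxazolidin-2-one | C=CC(=O)N1[C@H](Cc2ccccc2)COC1=O | intermediate
9 | (4R)-4-benzyl-3-[(1S)-4-{4-[(tert-butyldimethylsilyl)oxy]phenyl}cyclohex-3-ene-1-carbonyl]-1,3-oxazolidin-2-one | C1CC(c2ccc(O[Si](C)(C)C(C)(C)C)cc2)=CC[C@H]1C(=O)N1[C@H](Cc2ccccc2)COC1=O | intermediate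
10 | (1S)-4-{4-[(tert-butyldimethylsilyl)oxy]phenyl}-N-methoxy-N-methylcyclohex-3-ene-1-carboxamide | C1CC(c2ccc(O[Si](C)(C)C(C)(C)C)cc2)=CC[C@H]1C(=O)N(C)OC | intermediate
11 | (4-bromophenoxy)(tert-butyl)dimethylsilane | Brc1ccc(O[Si](C)(C)C(C)(C)C)cc1 | starting material
12 | {4-[(tert-butyldimethylsilyl)oxy]phenyl}magnesium bromide | Br[Mg]c1ccc(O[Si](C)(C)C(C)(C)C)cc1 | intermediate (not isolated)
13 | {4-[(tert-butyldimethylsilyl)oxy]phenyl}[(1S)-4-{4-[(tert-butyldimethylsilyl)oxy]phenyl}cyclohex-3-en-1-yl]methanone | C1CC(c2ccc(O[Si](C)(C)C(C)(C)C)cc2)=CC[C@H]1C(=O)c1ccc(O[Si](C)(C)C(C)(C)C)cc1 | intermediate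
14 | (R)-{4-[(tert-butyldimethylsilyl)oxy]phenyl}[(1S)-4-{4-[(tert-butyldimethylsilyl)oxy]phenyl}cyclohex-3-en-1-yl]methanol | C1CC(c2ccc(O[Si](C)(C)C(C)(C)C)cc2)=CC[C@H]1[C@H](c1ccc(O[Si](C)(C)C(C)(C)C)cc1)O | intermediate
15 | chloromethyl methyl ether | COCCl | starting material
16 | methoxymethyl ether of 14, tert-butyl(4-{(R)-(methoxymethoxy)[(1S)-4-{4-[(tert-butyldimethylsilyl)oxy]phenyl}cyclohex-3-en-1-yl]methyl}phenoxy)dimethylsilane | C1CC(c2ccc(O[Si](C)(C)C(C)(C)C)cc2)=CC[C@H]1[C@H](c1ccc(O[Si](C)(C)C(C)(C)C)cc1)OCOC | intermediate
17 | oxocarbenium triflate from 16 (CH2=O+ on the carbinol oxygen, configuration as in 16) | C1CC(c2ccc(O[Si](C)(C)C(C)(C)C)cc2)=CC[C@H]1[C@H](c1ccc(O[Si](C)(C)C(C)(C)C)cc1)[O+]=C.[O-]S(=O)(=O)C(F)(F)F | intermediate (not isolated)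
18 | bicyclic tertiary benzylic cation triflate (cation at C6 of the 2,6-diaryl-3-oxabicyclo[3.3.1]nonane, stereocentres as in 19) | C1C[C+](c3ccc(O[Si](C)(C)C(C)(C)C)cc3)[C@@H]2C[C@H]1[C@H](c1ccc(O[Si](C)(C)C(C)(C)C)cc1)OC2.[O-]S(=O)(=O)C(F)(F)F | intermediate (not isolated)
19 | (1S,2R,5S)-2,6-bis{4-[(tert-butyldimethylsilyl)oxy]phenyl}-3-oxabicyclo[3.3.1]non-6-ene | C1C=C(c3ccc(O[Si](C)(C)C(C)(C)C)cc3)[C@@H]2C[C@H]1[C@H](c1ccc(O[Si](C)(C)C(C)(C)C)cc1)OC2 | intermediate
20 | 6,7-cis-diol of 19, both hydroxyl groups on the face remote from the oxygen bridge | C1[C@H](O)[C@@](O)(c3ccc(O[Si](C)(C)C(C)(C)C)cc3)[C@@H]2C[C@H]1[C@H](c1ccc(O[Si](C)(C)C(C)(C)C)cc1)OC2 | intermediate (not isolated)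
21 | 2-[(2R,3R,5R)-5-{4-[(tert-butyldimethylsilyl)oxy]benzoyl}-2-{4-[(tert-butyldimethylsilyl)oxy]phenyl}oxan-3-yl]acetaldehyde | O=CC[C@H]2C[C@@H](C(=O)c3ccc(O[Si](C)(C)C(C)(C)C)cc3)CO[C@H]2c2ccc(O[Si](C)(C)C(C)(C)C)cc2 | intermediate
22 | {4-[(tert-butyldimethylsilyl)oxy]phenyl}[(3R,5S,6R)-6-{4-[(tert-butyldimethylsilyl)oxy]phenyl}-5-(prop-2-en-1-yl)oxan-3-yl]methanone | C=CC[C@H]2C[C@@H](C(=O)c3ccc(O[Si](C)(C)C(C)(C)C)cc3)CO[C@H]2c2ccc(O[Si](C)(C)C(C)(C)C)cc2 | intermediate
23 | (R)-{4-[(tert-butyldimethylsilyl)oxy]phenyl}[(3R,5S,6R)-6-{4-[(tert-butyldimethylsilyl)oxy]phenyl}-5-(prop-2-en-1-yl)oxan-3-yl]methanol | C=CC[C@H]2C[C@@H]([C@@H](O)c3ccc(O[Si](C)(C)C(C)(C)C)cc3)CO[C@H]2c2ccc(O[Si](C)(C)C(C)(C)C)cc2 | intermediate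
24 | tert-butyl(4-ethenylphenoxy)dimethylsilane | C=Cc1ccc(O[Si](C)(C)C(C)(C)C)cc1 | starting material
25 | tris(tert-butyldimethylsilyl) ether of 26 at the three phenols, carbinol free | CC(C)(C)[Si](C)(C)Oc1ccc(/C=C/C[C@H]2C[C@@H]([C@@H](O)c3ccc(O[Si](C)(C)C(C)(C)C)cc3)CO[C@H]2c2ccc(O[Si](C)(C)C(C)(C)C)cc2)cc1 | intermediate
26 | 4-[(1E)-3-{(2R,3S,5R)-5-[(R)-hydroxy(4-hydroxyphenyl)methyl]-2-(4-hydroxyphenyl)oxan-3-yl}prop-1-en-1-yl]phenol | Oc1ccc(/C=C/C[C@H]2C[C@@H]([C@@H](O)c3ccc(O)cc3)CO[C@H]2c2ccc(O)cc2)cc1 | target

## Step count and least certain steps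

Total step count: 15. Longest linear sequence: 14 steps (steps 1–3 and 5–15, from 1 to 26); step 4 is the only side branch.

Step 10 (key step).
- What may go wrong: heterolysis of the benzylic C2–O bond, which is activated by the para silyloxy group, either in oxocarbenium ion 17 or in product 19 under the silyl triflate. That would erode the C2 configuration or fragment the molecule. Ionisation of the acetal in the wrong direction (loss of the whole acetal carbon) and cationic oligomerisation of the styrene are further losses.
- Fallback, from 14 back to 19: formylation of 14 (formic acid, dicyclohexylcarbodiimide, CH2Cl2) would give formate F1. Reductive acetylation (i-Bu2AlH, CH2Cl2, −78 °C; then pyridine, 4-dimethylaminopyridine, Ac2O) would give the acetoxymethyl ether F2. In F2 acetate is the only good leaving group, so it should ionise in the right direction with a weaker Lewis acid (BF3·OEt2, CH2Cl2, −78 °C) to the same ion 17, and from there to 19.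

Step 8.
- What may go wrong: weak facial discrimination, because the small group is a secondary ring carbon rather than a methyl group and the substrate itself has no bias. The result would be a mixture of carbinol epimers.
- Fallback, from 13 back to 14: unselective reduction (NaBH4, CeCl3, MeOH–THF, −40 °C) would give 14 together with its carbinol epimer F3. After chromatographic separation F3 would be oxidised back to 13 with Dess–Martin periodinane and recycled. The reagent-controlled step is thereby replaced by separation and recycling.

Step 6.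
- What may go wrong: attack of the aluminium amide on the ring carbonyl of the auxiliary instead of the exocyclic one, because the acyl group is α-branched and has no neighbouring hydroxyl to direct the reagent. The auxiliary ring would then open.
- Fallback, from 9 back to 10: hydrolysis with LiOH and H2O2 (THF–H2O, 0 °C) would give acid F4 and return auxiliary 6. Coupling of F4 with N,O-dimethylhydroxylamine hydrochloride (EDC·HCl, 1-hydroxybenzotriazole, i-Pr2NEt, CH2Cl2) would then give 10.

Step 12.
- What may go wrong: base-induced loss of the C5 configuration, by enolisation of the aryl ketone or by β-elimination that opens the ring at C6–O1, and aldol condensation between the two carbonyl groups.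
- Fallback, from 21 back to 25, without any basic step while the ketone is present: Takai iodo-olefination (CrCl2, divalent chromium, with CHI3 in THF–dioxane at 0 °C) would give the (E)-vinyl iodide F5. Reduction as in step 13 would give iodo alcohol F6. Suzuki–Miyaura coupling of F6 with 4-[(tert-butyldimethylsilyl)oxy]phenylboronic acid (OB(O)c1ccc(O[Si](C)(C)C(C)(C)C)cc1) under Pd(PPh3)4 (zerovalent palladium) and aqueous K3PO4 in THF would give 25.

## Further compounds

F1 | step 10 | (R)-{4-[(tert-butyldimethylsilyl)oxy]phenyl}[(1S)-4-{4-[(tert-butyldimethylsilyl)oxy]phenyl}cyclohex-3-en-1-yl]methyl formate | C1CC(c2ccc(O[Si](C)(C)C(C)(C)C)cc2)=CC[C@H]1[C@H](c1ccc(O[Si](C)(C)C(C)(C)C)cc1)OC=O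
F2 | step 10 | acetoxymethyl ether of 14, {(R)-{4-[(tert-butyldimethylsilyl)oxy]phenyl}[(1S)-4-{4-[(tert-butyldimethylsilyl)oxy]phenyl}cyclohex-3-en-1-yl]methoxy}methyl acetate | C1CC(c2ccc(O[Si](C)(C)C(C)(C)C)cc2)=CC[C@H]1[C@H](c1ccc(O[Si](C)(C)C(C)(C)C)cc1)OCOC(C)=O
F3 | step 8 | (S)-{4-[(tert-butyldimethylsilyl)oxy]phenyl}[(1S)-4-{4-[(tert-butyldimethylsilyl)oxy]phenyl}cyclohex-3-en-1-yl]methanol | C1CC(c2ccc(O[Si](C)(C)C(C)(C)C)cc2)=CC[C@H]1[C@@H](c1ccc(O[Si](C)(C)C(C)(C)C)cc1)O
F4 | step 6 | (1S)-4-{4-[(tert-butyldimethylsilyl)oxy]phenyl}cyclohex-3-ene-1-carboxylic acid | C1CC(c2ccc(O[Si](C)(C)C(C)(C)C)cc2)=CC[C@H]1C(=O)O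
F5 | step 12 | {4-[(tert-butyldimethylsilyl)oxy]phenyl}{(3R,5R,6R)-6-{4-[(tert-butyldimethylsilyl)oxy]phenyl}-5-[(2E)-3-iodoprop-2-en-1-yl]oxan-3-yl}methanone | I/C=C/C[C@H]2C[C@@H](C(=O)c3ccc(O[Si](C)(C)C(C)(C)C)cc3)CO[C@H]2c2ccc(O[Si](C)(C)C(C)(C)C)cc2
F6 | step 12 | (R)-{4-[(tert-butyldimethylsilyl)oxy]phenyl}{(3R,5R,6R)-6-{4-[(tert-butyldimethylsilyl)oxy]phenyl}-5-[(2E)-3-iodoprop-2-en-1-yl]oxan-3-yl}methanol | I/C=C/C[C@H]2C[C@@H]([C@@H](O)c3ccc(O[Si](C)(C)C(C)(C)C)cc3)CO[C@H]2c2ccc(O[Si](C)(C)C(C)(C)C)cc2
A1 | alternative 1 | 1,5-bis[(4R)-4-benzyl-2-oxo-1,3-oxazolidin-3-yl]pentane-1,5-dione | O=C(CCCC(=O)N1[C@H](Cc2ccccc2)COC1=O)N1[C@H](Cc2ccccc2)COC1=O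
A2 | alternative 1 | 4-[(tert-butyldimethylsilyl)oxy]benzaldehyde | O=Cc1ccc(O[Si](C)(C)C(C)(C)C)cc1
A3 | alternative 1 | twofold-symmetric bis-anti-aldol adduct of A1 with two molecules of A2 | O=C(N1[C@H](Cc2ccccc2)COC1=O)[C@H]([C@@H](O)c1ccc(O[Si](C)(C)C(C)(C)C)cc1)C[C@@H]([C@@H](O)c1ccc(O[Si](C)(C)C(C)(C)C)cc1)C(=O)N1[C@H](Cc2ccccc2)COC1=O
A4 | alternative 2 | (1Z,3E)-2-{[(tert-butyldimethylsilyl)oxy]methyl}-1-methoxy-6-[(4-methoxybenzyl)oxy]hexa-1,3-diene | CO/C=C(CO[Si](C)(C)C(C)(C)C)/C=C/CCOCc1ccc(OC)cc1
A5 | alternative 2 | all-cis 2-{4-[(tert-butyldimethylsilyl)oxy]phenyl}-6-methoxy-3-{2-[(4-methoxybenzyl)oxy]ethyl}-5-{[(tert-butyldimethylsilyl)oxy]methyl}-3,6-dihydro-2H-pyran | CO[C@H]1O[C@@H](c2ccc(O[Si](C)(C)C(C)(C)C)cc2)[C@@H](CCOCc2ccc(OC)cc2)C=C1CO[Si](C)(C)C(C)(C)C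
A6 | alternative 3 | methyl 5-[(S)-{4-[(tert-butyldimethylsilyl)oxy]phenyl}(hydroxy)methyl]furan-3-carboxylate | O[C@@H](c1ccc(O[Si](C)(C)C(C)(C)C)cc1)c1cc(C(=O)OC)co1
A7 | alternative 3 | methyl 6-{4-[(tert-butyldimethylsilyl)oxy]phenyl}-2-hydroxy-5-oxo-5,6-dihydro-2H-pyran-3-carboxylate (lactol anomers) | O=C1C=C(C(=O)OC)C(O)O[C@H]1c1ccc(O[Si](C)(C)C(C)(C)C)cc1
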